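All constants were chosen freely, and the outcome is calculated.

At early times in Saturday's flask the full charge of starting material, the limiting reagent, faces closure to ring and loss to open dimer, and I carry the ratio of these two through both set-ups.

- Thursday's: starting material 0.50 mM; a single well-mixed tank run continuously and read at steady state, 6.0 s in it on average
- Saturday's: starting material 0.50 mM; time 6.0 s; everything together in a closed stirred flask, run for 6.0 s

    starting material → ring (k1 = 3.4 s⁻¹)
    ring ⇌ isomer of the product (K2 = 2.8, k2 = 0.12 s⁻¹)
    2 starting material → open dimer (k3 = 67000 M⁻¹ s⁻¹)
    starting material ⇌ dormant form (K4 = 25, k4 = 0.11 s⁻¹)

- in percentages every species weighs as the starting material in it: one open dimer counts as two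
- a doubled species enters its step squared and goes two at a time
- the stated concentrations are those of everything mixed, before any reaction; amounts are the same in each set-up
- run time (Saturday's): 6.0 s

1. the set-up with the highest amount of ring at the outlet or at the end, in percent of the starting material put in ("none" if the first two lie within 2 percentage points) (Thursday's / Saturday's / none)
2. amount of ring at the outlet or at the end, in percent of the starting material put in, Thursday's
3. amount of ring at the outlet or at the end, in percent of the starting material put in, Saturday's

At full charge, loss to open dimer runs at 67.0 s⁻¹ against 3.4 s⁻¹ for closure, a ratio of 19.7. This rate of loss to open dimer over the rate of closure to ring at full charge is my crowding number, a selectivity factor. With a fraction x of the charge present, the ratio is the crowding number times x.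

In Saturday's flask I sum closure's share as x falls, which gives the logarithm of one plus the crowding number, over the crowding number: 0.154 of the charge becomes ring. The dormant form's forward step is slower than closure, so I book it at 0.00498, and open dimer takes 0.841. The half-life of starting material by closure alone, 0.204 s, is far shorter than the run, so the ring then relaxes toward isomer of the product for about 6.0 s, keeping 0.540 of itself. Saturday's ring is 8.31%, and the isomer holds 0.0708.

Thursday's tank gives each portion 20.4 closure turnovers on average and holds starting material at one low fraction. Feed must equal what leaves, which puts that fraction at 0.0295. The tank's entries are then 0.0295 unreacted, 0.0195 dormant form, 0.350 open dimer and 0.602 closed, and these close the books. Of the closed part, isomer of the product takes a share, leaving Thursday's ring at 38.2%. I commit to Thursday's.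

The forecast also says Thursday's, with 38% for Thursday's and 8.3% for Saturday's, on the ground that the tank “holds it at about 0.015 mM so ring closure competes far better”.

The simulation gives Thursday's, with ring at 38.3% from Thursday's tank and 8.33% from Saturday's flask. Saturday's flask starts with loss to open dimer at 19.7 times closure's rate, while in Thursday's tank, at my fraction of 0.0295, that ratio is 0.581, and the outlet reads 35.0% as open dimer. For Saturday's flask left for 60.0 s the crowding number and my 0.154 made stand as they were, my relaxing factor keeps 0.263 of that, and the flask reads 4.04% ring.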